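All runs are calculated for an exercise; the scatter is artificial.

I cannot read the share of Q in Q plus E at 6.0 s off the ash run, whose first reading comes far later, at 6.00 min. So I solve the two ends and join them.

| flask | G | remark | time |
|---|---|---|---|
| ash | 0.30 M | run made earlier |  |
| flask | 0.20 M |  | 12 h |

ash run (percent of the G charged)

| time / min | Q / % | E / % |
|---|---|---|
| 6.00 | 49.9 | 0 |
| 12.0 | 70.4 | 2.8 |
| 30.0 | 85.8 | 2.8 |
| 80.0 | 88.6 | 0.1 |

(readings scatter by 1 percentage point)

* share of Q in Q plus E at 6.0 s
* share of Q in Q plus E at 12 h
* which of Q and E there is more of at 12 h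

- the numbers in the tables scatter by 1 percentage point (one standard deviation)
- a reading or a percentage of Q counts all its forms, free or not

First instants, in the flask. Q has taken about half of the charge by 6.00 min in the ash run, so at 6.0 s nearly all of the G in the flask still stands. I take Q and E as two branches from G, each first order in G. Their amounts then stand as their rates, and the charge cancels from the ratio.

The middle. That ratio holds while both branches draw on G, so each pair of readings estimates the same thing. One pair is too noisy: E reads 0%, then 2.8%, with a scatter of 1 percentage point. So I pool them. Summed over the ash run, Q gives 295% and E gives 5.70%, which makes 98.1%. I carry this branch share (selectivity), summed Q over summed Q plus E. Its scatter is about 0.67 points.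

The end. In the ash run Q moves from 85.8% at 30.0 min to 88.6% at 80.0 min, so little net Q is still being made, and I keep the ratio as my estimate for the late time. The last E reading, 0.1%, lies below the one before it, which speaks against that estimate. But the branch share expects 1.71% there, within two standard deviations. So I commit to 98.1% at both ends, with Q ahead.

The forecast says 98% at 6.0 s and 99% at 12 h, higher than mine at the late time, with Q ahead: “So Q should dominate from the start”.

The flask gives 98.1% at 6.0 s and 98.0% at 12 h, with Q at 84.7% and E at 1.74%. At 12.0 h G stands at 0.632% in the flask, and the net turnover of the path to E is 1.74%; the branch share lies 0.10 points above the late value.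

    Q → D (k = 4.82 × 10⁻⁵ s⁻¹)
    X ⇌ Q, rate k2*(cs2 - [Q]) while solid is left; crystals form when [Q] > cs2 (solubility = 5.20 mM, k = 0.143 s⁻¹)
    G ⇌ Q (K = 4.11, k = 0.00220 s⁻¹)
    G ⇌ E (K = 2.73, k = 4.25 × 10⁻⁵ s⁻¹)
    2 G → L (k = 9.12 × 10⁻⁴ M⁻¹ s⁻¹)

The neighbour flask, charged with 0.050 M of G, starts at 98.1%, beside the branch share of 98.1%. At 12 h it stands 3.9 points below that share, at 94.2%, with E at 4.28% and G still at 2.51%.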